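**Retrosynthetic overview**
- The strategy rests on ring A: a phloroglucinol whose three oxygens (O5 on C5, O7 on C7, ring oxygen O1 on C8a) must be told apart, with prenyl on C8 between C7 and C8a.
- Ring A is cut at C8–C8a, C6–C7 and C4a–C8a into 3-ethoxycyclobutenone (C8a, C4a, C5, C6) and a prenyl-substituted siloxyalkyne (C8, C7). The benzannulation delivers O1 as free phenol, O7 as silyl ether and O5 as ethyl ether.
- Ring C is cut at C4–C4a (ortho-formylation of the only free ortho carbon), C3–C4 (addition of the ring B acetylide) and O1–C2 (6-endo closure of the o-hydroxyaryl ynone).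
- Order of rings: ring B is bought (2,4-dihydroxybenzaldehyde), ring A is built in step 2, ring C is closed in step 8; de-ethylation and desilylation follow.

Key step: step 2

Remark on the chemistry: 1, 5 and 11 are taken as bought. Ring C is closed through an o-hydroxyaryl ynone under basic conditions, because the prenyl group and the aryl silyl ethers would not survive an acid-mediated acylation.

**Route**

Step 1
Reactants: 1 ethyl 4-methylpent-3-enoate
Product: 4 triisopropyl[(5-methylhex-4-en-1-yn-1-yl)oxy]silane, via dibromoketone enolate 2 (not isolated), via lithium ynolate 3 (not isolated)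
Conditions: CH2Br2, lithium 2,2,6,6-tetramethylpiperidide (LiTMP), THF, −78 °C; then 1; LiN(SiMe3)2; n-BuLi, −78 °C to rt; then i-Pr3SiOTf, −78 to 0 °C
Reagents that add atoms: dibromomethane, BrCBr; triisopropylsilyl trifluoromethanesulfonate, CC(C)[Si](OS(=O)(=O)C(F)(F)F)(C(C)C)C(C)C
Why: Kowalski ester homologation, in which LiCHBr2 should add to the ester carbonyl at −78 °C faster than it removes an α-proton, enolate 2 undergoes bromine–lithium exchange and 1,2-shift of the prenyl group to ynolate 3, and the bulky silyl triflate silylates 3 on oxygen.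

Step 2
Reactants: 4 triisopropyl[(5-methylhex-4-en-1-yn-1-yl)oxy]silane; 5 3-ethoxycyclobut-2-en-1-one
Product: 9 5-ethoxy-2-(3-methylbut-2-en-1-yl)-3-(triisopropylsilyloxy)phenol, via vinylketene 6 (not isolated), via vinylcyclobutenone 7 (not isolated), via dienylketene 8 (not isolated)
Conditions: 4 (1.2 equiv), toluene, 110–130 °C, sealed tube, slow addition of 5
Reagents that add atoms: none
Why: Proposed new method: heat should open 5 by a four-electron electrocyclic reaction to 3-ethoxyvinylketene 6, the siloxyalkyne adds to the ketene C=C in a [2+2] cycloaddition (forming C8–C8a and C6–C7) to give 7, and reversible four-electron opening of 7 gives the (3E)-dienylketene 8. The closest known reaction is the Danheiser benzannulation of 3-alkyl- and 3-arylcyclobutenones with siloxyalkynes; the 3-alkoxy donor on the cyclobutenone is the untested element, supported by the known thermal opening of 3-alkoxycyclobutenones to alkoxyvinylketenes that are trapped by alcohols. Ring A is closed by six-electron disrotatory electrocyclisation of 8, which re-forms C4a–C8a, and the cyclohexadienone enolises to the phenol. The product has no stereocentre, and the sp3 carbon of 7 is lost on ring opening. The step needs the regiochemistry of the ketene–alkyne cycloaddition, and the polarisation of the siloxyalkyne secures it: the prenyl-bearing carbon is the nucleophilic one and bonds to the ketene carbonyl carbon, so prenyl ends ortho to the new hydroxyl, between C8a and the silylated C7. Slow addition of 5 and a small excess of 4 should keep the ketene from acylating the product phenol, and the triisopropylsilyl group slows the 1,3-silyl shift of 4 to a silylketene.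

Step 3
Reactants: 9 5-ethoxy-2-(3-methylbut-2-en-1-yl)-3-(triisopropylsilyloxy)phenol
Product: 10 6-ethoxy-2-hydroxy-3-(3-methylbut-2-en-1-yl)-4-(triisopropylsilyloxy)benzaldehyde
Conditions: MgCl2, Et3N, (CH2O)n, THF, 65 °C; aq NH4Cl
Reagents that add atoms: paraformaldehyde (as formaldehyde), C=O
Why: Casnati–Skattebøl ortho-formylation, in which the magnesium phenoxide delivers formaldehyde to the only free ortho carbon (the future C4a) and hydride transfer to a second formaldehyde gives the salicylaldehyde without touching prenyl, ethyl ether or silyl ether.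

Step 4
Reactants: 11 2,4-dihydroxybenzaldehyde
Product: 12 2,4-bis(triisopropylsilyloxy)benzaldehyde
Conditions: i-Pr3SiOTf, 2,6-lutidine, CH2Cl2, 0 °C to rt
Reagents that add atoms: triisopropylsilyl trifluoromethanesulfonate, CC(C)[Si](OS(=O)(=O)C(F)(F)F)(C(C)C)C(C)C
Why: Silylation of both phenols with a silyl triflate and a hindered base, reactive enough for the hydrogen-bonded 2-hydroxyl.

Step 5
Reactants: 12 2,4-bis(triisopropylsilyloxy)benzaldehyde
Product: 13 1-(2,2-dibromoethenyl)-2,4-bis(triisopropylsilyloxy)benzene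
Conditions: CBr4, PPh3, CH2Cl2, 0 °C
Reagents that add atoms: carbon tetrabromide, BrC(Br)(Br)Br
Why: Ramirez dibromo-olefination (first stage of the Corey–Fuchs sequence) of a non-enolisable aryl aldehyde, to which aryl silyl ethers are inert.

Step 6
Reactants: 13 1-(2,2-dibromoethenyl)-2,4-bis(triisopropylsilyloxy)benzene; 10 6-ethoxy-2-hydroxy-3-(3-methylbut-2-en-1-yl)-4-(triisopropylsilyloxy)benzaldehyde
Product: 15 rac-3-[2,4-bis(triisopropylsilyloxy)phenyl]-1-[6-ethoxy-2-hydroxy-3-(3-methylbut-2-en-1-yl)-4-(triisopropylsilyloxy)phenyl]prop-2-yn-1-ol, via lithium acetylide 14 (not isolated)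
Conditions: 13 (2.2 equiv), n-BuLi (4.4 equiv), THF, −78 to 0 °C; then 10, −78 to 0 °C; aq NH4Cl
Reagents that add atoms: none
Why: Second stage of the Corey–Fuchs sequence (bromine–lithium exchange and Fritsch–Buttenberg–Wiechell shift) gives acetylide 14, of which one equivalent deprotonates the phenol of 10 and the second adds to the aldehyde to form C3–C4; the new carbinol centre forms racemic, without control, and is removed in step 7.

Step 7
Reactants: 15 rac-3-[2,4-bis(triisopropylsilyloxy)phenyl]-1-[6-ethoxy-2-hydroxy-3-(3-methylbut-2-en-1-yl)-4-(triisopropylsilyloxy)phenyl]prop-2-yn-1-ol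
Product: 16 3-[2,4-bis(triisopropylsilyloxy)phenyl]-1-[6-ethoxy-2-hydroxy-3-(3-methylbut-2-en-1-yl)-4-(triisopropylsilyloxy)phenyl]prop-2-yn-1-one
Conditions: activated MnO2 (excess), CH2Cl2, rt (crude 15 used at once)
Reagents that add atoms: none
Why: MnO2 oxidation of a benzylic and propargylic alcohol, selective over the prenyl alkene and the silyl ethers, with the product held by the hydrogen bond between phenol and carbonyl.

Step 8
Reactants: 16 3-[2,4-bis(triisopropylsilyloxy)phenyl]-1-[6-ethoxy-2-hydroxy-3-(3-methylbut-2-en-1-yl)-4-(triisopropylsilyloxy)phenyl]prop-2-yn-1-one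
Product: 18 2-[2,4-bis(triisopropylsilyloxy)phenyl]-5-ethoxy-8-(3-methylbut-2-en-1-yl)-7-(triisopropylsilyloxy)-4H-chromen-4-one, via enaminone 17 (not isolated)
Conditions: Et2NH, EtOH–THF, rt to 50 °C
Reagents that add atoms: none
Why: Amine-mediated cyclisation of an o-hydroxyaryl ynone, in which Et2NH adds to the ynone to give enaminone 17, whose β-carbon is the only electrophilic site, so the phenol closes ring C in the 6-endo mode (O1–C2) with loss of Et2NH and the 5-exo aurone cannot form.

Step 9
Reactants: 18 2-[2,4-bis(triisopropylsilyloxy)phenyl]-5-ethoxy-8-(3-methylbut-2-en-1-yl)-7-(triisopropylsilyloxy)-4H-chromen-4-one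
Product: 19 2-[2,4-bis(triisopropylsilyloxy)phenyl]-5-hydroxy-8-(3-methylbut-2-en-1-yl)-7-(triisopropylsilyloxy)-4H-chromen-4-one
Conditions: BCl3 (1 M in CH2Cl2), CH2Cl2, −78 to 0 °C; then cold aq NaHCO3
Reagents that add atoms: none
Why: Chelation-controlled ether cleavage, in which BCl3 binds between the C4 carbonyl and the peri O5 so that only the ethyl ether is cleaved, while O7 stays silylated and the prenyl group cannot cyclise onto it.

Step 10
Reactants: 19 2-[2,4-bis(triisopropylsilyloxy)phenyl]-5-hydroxy-8-(3-methylbut-2-en-1-yl)-7-(triisopropylsilyloxy)-4H-chromen-4-one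
Product: 20 2-(2,4-dihydroxyphenyl)-5,7-dihydroxy-8-(3-methylbut-2-en-1-yl)-4H-chromen-4-one
Conditions: Bu4NF, AcOH, THF, 0 °C
Reagents that add atoms: none
Why: Fluoride cleavage of the three aryl silyl ethers, buffered with acetic acid so that the polyphenol does not stand as an air-sensitive phenoxide.

**Compound list**
1 | ethyl 4-methylpent-3-enoate | CCOC(=O)CC=C(C)C | starting material
2 | lithium 1,1-dibromo-5-methylhexa-1,4-dien-2-olate | [Li+].[O-]C(CC=C(C)C)=C(Br)Br | intermediate
3 | lithium 5-methylhex-4-en-1-yn-1-olate | [Li+].[O-]C#CCC=C(C)C | intermediate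
4 | triisopropyl[(5-methylhex-4-en-1-yn-1-yl)oxy]silane | CC(C)=CCC#CO[Si](C(C)C)(C(C)C)C(C)C | intermediate
5 | 3-ethoxycyclobut-2-en-1-one | CCOC1=CC(=O)C1 | starting material
6 | 3-ethoxybuta-1,3-dien-1-one | C=C(OCC)C=C=O | intermediate
7 | rac-4-(1-ethoxyethenyl)-2-(3-methylbut-2-en-1-yl)-3-(triisopropylsilyloxy)cyclobut-2-en-1-one | O=C1C(CC=C(C)C)=C(O[Si](C(C)C)(C(C)C)C(C)C)C1C(OCC)=C | intermediate
8 | (3E)-5-ethoxy-2-(3-methylbut-2-en-1-yl)-3-(triisopropylsilyloxy)hexa-1,3,5-trien-1-one | O=C=C(CC=C(C)C)/C(O[Si](C(C)C)(C(C)C)C(C)C)=C\C(OCC)=C | intermediate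
9 | 5-ethoxy-2-(3-methylbut-2-en-1-yl)-3-(triisopropylsilyloxy)phenol | CCOc1cc(O)c(CC=C(C)C)c(O[Si](C(C)C)(C(C)C)C(C)C)c1 | intermediate
10 | 6-ethoxy-2-hydroxy-3-(3-methylbut-2-en-1-yl)-4-(triisopropylsilyloxy)benzaldehyde | CCOc1cc(O[Si](C(C)C)(C(C)C)C(C)C)c(CC=C(C)C)c(O)c1C=O | intermediate
11 | 2,4-dihydroxybenzaldehyde | O=Cc1ccc(O)cc1O | starting material
12 | 2,4-bis(triisopropylsilyloxy)benzaldehyde | O=Cc1ccc(O[Si](C(C)C)(C(C)C)C(C)C)cc1O[Si](C(C)C)(C(C)C)C(C)C | intermediate
13 | 1-(2,2-dibromoethenyl)-2,4-bis(triisopropylsilyloxy)benzene | BrC(Br)=Cc1ccc(O[Si](C(C)C)(C(C)C)C(C)C)cc1O[Si](C(C)C)(C(C)C)C(C)C | intermediate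
14 | lithium [2,4-bis(triisopropylsilyloxy)phenyl]acetylide | [Li+].[C-]#Cc1ccc(O[Si](C(C)C)(C(C)C)C(C)C)cc1O[Si](C(C)C)(C(C)C)C(C)C | intermediate
15 | rac-3-[2,4-bis(triisopropylsilyloxy)phenyl]-1-[6-ethoxy-2-hydroxy-3-(3-methylbut-2-en-1-yl)-4-(triisopropylsilyloxy)phenyl]prop-2-yn-1-ol (racemic carbinol) | CCOc1cc(O[Si](C(C)C)(C(C)C)C(C)C)c(CC=C(C)C)c(O)c1C(O)C#Cc1ccc(O[Si](C(C)C)(C(C)C)C(C)C)cc1O[Si](C(C)C)(C(C)C)C(C)C | intermediate
16 | 3-[2,4-bis(triisopropylsilyloxy)phenyl]-1-[6-ethoxy-2-hydroxy-3-(3-methylbut-2-en-1-yl)-4-(triisopropylsilyloxy)phenyl]prop-2-yn-1-one | CCOc1cc(O[Si](C(C)C)(C(C)C)C(C)C)c(CC=C(C)C)c(O)c1C(=O)C#Cc1ccc(O[Si](C(C)C)(C(C)C)C(C)C)cc1O[Si](C(C)C)(C(C)C)C(C)C | intermediate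
17 | 3-[2,4-bis(triisopropylsilyloxy)phenyl]-3-(diethylamino)-1-[6-ethoxy-2-hydroxy-3-(3-methylbut-2-en-1-yl)-4-(triisopropylsilyloxy)phenyl]prop-2-en-1-one (E/Z not fixed) | CCOc1cc(O[Si](C(C)C)(C(C)C)C(C)C)c(CC=C(C)C)c(O)c1C(=O)C=C(N(CC)CC)c1ccc(O[Si](C(C)C)(C(C)C)C(C)C)cc1O[Si](C(C)C)(C(C)C)C(C)C | intermediate
18 | 2-[2,4-bis(triisopropylsilyloxy)phenyl]-5-ethoxy-8-(3-methylbut-2-en-1-yl)-7-(triisopropylsilyloxy)-4H-chromen-4-one | CCOc1cc(O[Si](C(C)C)(C(C)C)C(C)C)c(CC=C(C)C)c2oc(-c3ccc(O[Si](C(C)C)(C(C)C)C(C)C)cc3O[Si](C(C)C)(C(C)C)C(C)C)cc(=O)c12 | intermediate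
19 | 2-[2,4-bis(triisopropylsilyloxy)phenyl]-5-hydroxy-8-(3-methylbut-2-en-1-yl)-7-(triisopropylsilyloxy)-4H-chromen-4-one | Oc1cc(O[Si](C(C)C)(C(C)C)C(C)C)c(CC=C(C)C)c2oc(-c3ccc(O[Si](C(C)C)(C(C)C)C(C)C)cc3O[Si](C(C)C)(C(C)C)C(C)C)cc(=O)c12 | intermediate
20 | 2-(2,4-dihydroxyphenyl)-5,7-dihydroxy-8-(3-methylbut-2-en-1-yl)-4H-chromen-4-one | CC(C)=CCc1c(O)cc(O)c2c(=O)cc(-c3ccc(O)cc3O)oc12 | target

**Step count**
Total: 10 steps. Longest linear sequence: 8 steps (1, 2, 3, 6, 7, 8, 9, 10).

**Steps most likely to fail**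

Step 2. The donor-substituted cyclobutenone may open too slowly, so that 1,3-silyl shift of the siloxyalkyne to a silylketene, ketene dimerisation, or O-acylation of the product phenol by the vinylketene take over. The fallback uses known chemistry and changes the approach from benzannulation to directed metalation of a preformed phloroglucinol. Because ring A is a branch of its own, the fallback does not set out from a numbered compound: compounds 1 to 8 are given up, it starts from bought 5-ethoxybenzene-1,3-diol F1, and it comes back to the route at 9. Both hydroxyls of F1 are protected with MOMCl and i-Pr2NEt to give 1-ethoxy-3,5-bis(methoxymethoxy)benzene F2. Directed ortho-lithiation with n-BuLi in THF at 0 °C should go to the carbon between the two MOM ethers, and transmetalation with CuI and alkylation with prenyl bromide should give 5-ethoxy-1,3-bis(methoxymethoxy)-2-(3-methylbut-2-en-1-yl)benzene F3. HCl in MeOH at rt removes the MOM groups to give the symmetrical 5-ethoxy-2-(3-methylbut-2-en-1-yl)benzene-1,3-diol F4. One equivalent of i-Pr3SiCl with imidazole silylates one of the two equivalent hydroxyls and gives 9, which enters step 3 unchanged.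

Step 1. The β,γ-unsaturated ester has unusually acidic α-protons, so deprotonation by the carbenoid and migration of the double bond into conjugation may compete with addition to the carbonyl. The fallback sets out from 1, replaces ester homologation by oxidation of an acetylide, and comes back to the route at ynolate 3 and then 4. Reduction of 1 with i-Bu2AlH in CH2Cl2 at −78 °C should give 4-methylpent-3-enal F5, used crude. Colvin homologation with lithiated Me3SiCHN2 (from LiN(i-Pr)2, THF, −78 °C to rt) should give 5-methylhex-4-en-1-yne F6. Deprotonation with n-BuLi and oxidation of the lithium acetylide with LiOO-t-Bu (from t-BuOOH and LiN(SiMe3)2, −78 to 0 °C) should give ynolate 3, which is silylated with i-Pr3SiOTf to 4 as in step 1.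

Step 9. An ethyl ether is cleaved more slowly than a methyl ether, and at the longer time or higher temperature needed, hydrogen chloride may add to the prenyl alkene, or a silyl group may be lost and the alkene may then cyclise onto O7. The fallback sets out from 18, replaces Lewis-acid cleavage by nucleophilic dealkylation under basic conditions, and comes back to the route at 20. Bu4NF with AcOH in THF removes the three silyl groups of 18 to give 2-(2,4-dihydroxyphenyl)-5-ethoxy-7-hydroxy-8-(3-methylbut-2-en-1-yl)-4H-chromen-4-one F7. Sodium ethanethiolate (NaSEt) in DMF at 110–130 °C should then remove the ethyl group by SN2 attack on its CH2 and give 20, under conditions that do not touch the prenyl alkene.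

**Further compounds**
F1 | step 2 | 5-ethoxybenzene-1,3-diol (bought) | CCOc1cc(O)cc(O)c1
F2 | step 2 | 1-ethoxy-3,5-bis(methoxymethoxy)benzene | CCOc1cc(OCOC)cc(OCOC)c1
F3 | step 2 | 5-ethoxy-1,3-bis(methoxymethoxy)-2-(3-methylbut-2-en-1-yl)benzene | CCOc1cc(OCOC)c(CC=C(C)C)c(OCOC)c1
F4 | step 2 | 5-ethoxy-2-(3-methylbut-2-en-1-yl)benzene-1,3-diol | CCOc1cc(O)c(CC=C(C)C)c(O)c1
F5 | step 1 | 4-methylpent-3-enal | CC(C)=CCC=O
F6 | step 1 | 5-methylhex-4-en-1-yne | CC(C)=CCC#C
F7 | step 9 | 2-(2,4-dihydroxyphenyl)-5-ethoxy-7-hydroxy-8-(3-methylbut-2-en-1-yl)-4H-chromen-4-one | CCOc1cc(O)c(CC=C(C)C)c2oc(-c3ccc(O)cc3O)cc(=O)c12
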